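## The problem

The target is a 9,9'-epoxylignan. Its tetrahydrofuran (ring C) carries at C8' a benzyl group ending in the guaiacyl ring A (through C7'), and at the neighbouring C8 a secondary benzylic carbinol C7 bearing the syringyl ring B. The three stereocentres are contiguous, (7S,8R,8'R), with the two ring substituents trans. They are not equally hard. C8 lies next to C7, so whenever C7 is a carbonyl carbon C8 can epimerise and will settle trans to the C8' substituent; C8' is therefore the centre that must be fixed in the absolute sense. C7 lies outside the ring, where C8 offers only a weak bias, and needs reagent control. The sensitive parts are the two free phenols and above all the 4-hydroxybenzylic alcohol at C7, which ionises toward a quinone methide in acid, is prone to hydrogenolysis and oxidises easily; the C7 hydroxyl should appear late and the phenols stay masked to the end. The feature that opens a short route is that O–C9'–C8'–C7' is a propargyl alcohol in disguise and C9–C8–C7 a methylidenemalonate in disguise (methylene carbon C9, malonate carbon C8, one ester carbon C7). If C8'=C7' is accepted as an exocyclic arylidene, ring C, the attachment of ring A and the C7 carbon can be assembled from three achiral pieces in one palladium-mediated operation.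

## Retrosynthesis

The last disconnection removes only protecting groups: 18 comes from the bis(benzyl ether) 17 by cleavage of the two aryl O–CH2Ph bonds. Benzyl is preferred to silyl or acetal protection because the ring A ether must pass through alkoxide in DMSO, chloride at 160 °C, Grignard and organolithium reagents and borane, and because its removal needs neither acid nor fluoride. The forward reaction must cleave two phenolic benzyl ethers and leave the benzylic C7–O bond intact.

The C7–H bond is cut next, leading from alcohol 17 to aryl ketone 16. The neighbouring choice, making C7–aryl by adding an aryl metal to an aldehyde, would set C7 under the weak bias of C8 alone. A ketone lets an enantioselective catalyst decide and keeps C8 epimerisable toward trans as a safeguard. 16 has one stereocentre fewer; the forward reaction must deliver hydride to one face under reagent control.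

Cutting the C7–aryl bond of 16 gives the N-methoxy-N-methylamide 12 and the aryllithium 15, which comes from bromide 14 and so from the commercial bromophenol 13. This is the convergent cut: ring B arrives as a nucleophile in one step and the amide ensures single addition. 12 is a small tetrahydrofuran with two stereocentres and no ring B.

Amide 12 is an acyl derivative of the trans ester 11, and 11 is simplified by restoring a second ester at C8, which gives the geminal diester 9. This removes C8 from the stereochemical problem: in 9 only C8' is stereogenic, and de-ethoxycarbonylation followed by base equilibration (through the epimer mixture 10) lets C8' dictate C8. Losing the ester before the ring stereocentre is in place would leave an acidic proton beside an exocyclic alkene that could then migrate. The forward step has to remove one ester and end at the thermodynamic trans isomer.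

Diester 9 is related to the arylidene diester 8 by the C8'–H and C7'–H bonds. 8 is achiral, its alkene has one fixed geometry and, flanked by a quaternary carbon, cannot shift by enolisation. A single enantioselective hydrogenation therefore introduces all the absolute stereochemistry of the ring, at the cost of one catalytic step instead of an auxiliary or a resolution. The forward reaction must reduce a hindered trisubstituted alkene with high facial selectivity and spare the benzyl ether.

The strategic cut dissolves 8 into three achiral parts by breaking O–C9, C8–C8' and C7'–aryl: propargyl alcohol 5 (O, C9', C8', C7'), methylidenemalonate 2 (C9, C8 and the future C7) and aryl iodide 4 (ring A). These bonds could be made one at a time by etherification, a separate cyclisation and a cross-coupling. The sequence of conjugate addition, carbopalladation and reductive elimination makes all three in one flask through alkoxide 6 and enolate 7, and its mechanism fixes the alkene geometry. This is the largest simplification of the route. The forward reaction needs clean oxygen addition to a polymerisation-prone acceptor, 5-exo closure and anti addition across the alkyne.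

The remaining precursors are one step from commerce: 2 by methylenation of diethyl malonate 1, 4 by O-benzylation of iodophenol 3, and 14 by O-benzylation of 13.

## Roads not taken

Alternative 1: The cuts are C7–C8 and C8'–C7' on a preformed five-membered ring. The chiral butenolide (5R)-5-(l-menthyloxy)furan-2(5H)-one A1 would take up the lithio derivative of the syringyl dithiane A2 at its β-carbon (C7–C8), and the lactone enolate would be benzylated in the same flask by the guaiacyl benzylic bromide A3 (C8'–C7') to give the trans,trans lactone A4.
- Merits: the acetal stereocentre directs both additions anti, so C8 and C8' are set together in the right relative and absolute sense, with control that is well established for this tandem process. Both aryl rings are in place after one operation.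
- Weak points: ring C is not yet a tetrahydrofuran, so the lactone acetal must be reduced to the 1,4-diol and closed again to the ether. The dithiane must be unmasked to the C7 ketone by oxidative or alkylative thioacetal cleavage beside two electron-rich arenes. The route would then meet ketone 16 and still face the same late reduction at C7. The auxiliary is stoichiometric, A1, A2 and A3 each need two or three steps, and sulfur residues are unwelcome before a hydrogenolysis over Pd/C.
- Comparison: in certainty of the C8/C8' configuration this road is the better one. The chosen plan offers a ring C made directly at the ether oxidation level, catalytic rather than auxiliary-borne chirality, no thioacetal chemistry and a total count lower by roughly three steps.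

Alternative 2: Ring C would be closed last, at C8'–C9'. The acyclic (phenylselanyl)methyl ether A5, which already holds C7 (as silyl ether) and C8 and carries an E-configured styrene toward ring A, would be treated with a tin hydride. The alkoxymethyl radical adds 5-exo-trig to C8', the benzylic radical at C7' is reduced, and the fully protected target A6 results.
- Merits: C7 is set early by dependable acyclic stereocontrol (for example an auxiliary aldol), so no late ketone reduction beside a stereocentre is needed. The cyclisation delivers the whole skeleton at the final oxidation level.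
- Weak points: C8' arises under substrate control only, and a substituent at C8 (position 4 of the hexenyl radical) gives the trans ring as the major but rarely the sole product. The alkoxymethyl radical can reach the doubly activated C7–H by 1,5-hydrogen transfer. The aldol partner needed for A5 is a β,γ-unsaturated acyl unit that tends to slip into conjugation with ring A. Selenium and tin reagents are used stoichiometrically near the end.
- Comparison: in the handling of C7 this road is at least as good as the chosen one, which relies on reagent control in step 9. The chosen plan answers with a C8' centre set by a catalyst, a C8 centre set by equilibrium and a much shorter way to its cyclisation substrate.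

Alternative 3: Both ring bonds C8–C9 and C8'–C9' would be formed at once. The E-configured enoyl oxazolidinone A7, carrying the auxiliary enantiomer that delivers the (3R,4R) ring, would be exposed to chloromethyl (trimethylsilyl)methyl ether A8 and a fluoride source. The unsubstituted carbonyl ylide A9 released from A8 adds across C8=C8' to give the trans acyl oxazolidinone A10, and transamidation would lead to amide 12 and the same endgame.
- Merits: on paper this is the shortest road. One step makes the ring, the E geometry passes stereospecifically into the trans relationship, and no decarboxylation or hydrogenation is needed, so 12 would be reached in about two steps fewer.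
- Weak points: the ylide is small, unstabilised and very reactive, and the transition state is early. The fluoride conditions exclude the chelating Lewis acid that normally locks an acyl oxazolidinone in one conformation, so facial discrimination may be weak and the diastereomers would have to be separated, which amounts to a resolution. The γ-protons of A7 are benzylic and vinylogously acidic, so basic fluoride may move the double bond toward ring A.
- Comparison: in step economy this road is better. The chosen plan offers an absolute configuration from a tunable catalyst acting on an achiral alkene of fixed geometry, with the antipodal ligand and a wide ligand family in reserve, and a key step whose regio- and stereochemical course is known for its reaction type.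

Key step: step 3

Assumption: the facial sense of the iridium catalyst on 8 is taken by analogy, not from a firm model, to be such that the (S)-configured ligand gives (R) at C8'; the mirror-image ligand is used without other change if the opposite sense is found.

## Route

Step 1
Reactants: 1 diethyl malonate
Product: 2 diethyl methylidenemalonate
Conditions: (CH2O)n, Cu(OAc)2 (cat.), KOAc (cat.), AcOH, 100 °C; distillation under reduced pressure
Reagents that add atoms: formaldehyde (as paraformaldehyde), C=O
Why: Knoevenagel condensation of an active methylene compound with formaldehyde; oligomers crack to the monomer on distillation, which is kept cold and used promptly because traces of base polymerise it.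

Step 2
Reactants: 3 4-iodo-2-methoxyphenol
Product: 4 1-(benzyloxy)-4-iodo-2-methoxybenzene
Conditions: BnBr, K2CO3, DMF, 25 °C
Reagents that add atoms: benzyl bromide, BrCc1ccccc1
Why: Williamson ether synthesis of a phenol with a benzylic halide; the aryl iodide is inert to carbonate.

Step 3
Reactants: 5 propargyl alcohol; 2 diethyl methylidenemalonate; 4 1-(benzyloxy)-4-iodo-2-methoxybenzene
Product: 8 diethyl (Z)-4-[4-(benzyloxy)-3-methoxybenzylidene]dihydrofuran-3,3(2H)-dicarboxylate, via potassium prop-2-yn-1-olate 6 (not isolated), via potassium malonate enolate 7 (not isolated)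
Conditions: 5 (1.3 equiv), KOtBu (1.25 equiv), THF, 0 °C; 2 (1.25 equiv) in THF added slowly at −20 °C; then 4 (1.0 equiv), PdCl2(PPh3)2 (5 mol %) pre-reduced with n-BuLi (10 mol %), DMSO, 25 °C
Reagents that add atoms: none
Why: KOtBu converts 5 into alkoxide 6, whose oxa-Michael addition to the β-unsubstituted acceptor 2 forms O–C9 and leaves the stabilised enolate 7. Zerovalent palladium, made from PdCl2(PPh3)2 and n-BuLi, inserts into the C–I bond of 4, and the resulting arylpalladium iodide (divalent palladium) coordinates the alkyne of 7. The enolate carbon attacks the activated alkyne from the face opposite to palladium in a 5-exo-dig closure (C8–C8', ring C), and reductive elimination from the vinyl(aryl)palladium intermediate forms C7'–aryl and returns zerovalent palladium. The closest known reaction type is the palladium-mediated three-component coupling of propargyl alkoxides, alkylidenemalonates and aryl halides, an extension of the cyclisation–coupling of alkynyl malonates in which 2 is a less explored acceptor. No stereocentre is created; the anti addition places ring A trans to C8 and so gives only the Z alkene. The 5-exo mode is secured by the three-atom tether between the enolate carbon and the alkyne, which puts the internal alkyne carbon within reach and the terminal one not. Oxygen addition is favoured over oligomerisation of 2 by adding fresh 2 slowly to a slight excess of the unhindered alkoxide at low temperature, the tertiary enolate 7 being the slower Michael donor, and a slight deficit of KOtBu relative to 5 leaves no free tert-butoxide to isomerise the propargyl ether. Intramolecular attack on the palladium-bound alkyne is expected to outrun intermolecular arylation of the enolate or of the terminal alkyne.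

Step 4
Reactants: 8 diethyl (Z)-4-[4-(benzyloxy)-3-methoxybenzylidene]dihydrofuran-3,3(2H)-dicarboxylate
Product: 9 diethyl (4R)-4-[4-(benzyloxy)-3-methoxybenzyl]dihydrofuran-3,3(2H)-dicarboxylate
Conditions: [Ir(cod)(L)][B(3,5-(CF3)2C6H3)4] (L = (S)-4-tert-butyl-2-[2-(diphenylphosphanyl)phenyl]-4,5-dihydrooxazole; 2 mol %), H2 (50 bar), CH2Cl2, 25 °C
Reagents that add atoms: none
Why: Iridium-catalysed asymmetric hydrogenation of a trisubstituted aryl alkene of the α-substituted cinnamyl ether type; the N,P-ligated cationic iridium hydride should tell the faces apart through the large steric difference between the quaternary C8 and the C9' methylene, so the fixed Z geometry becomes one configuration at C8', and benzyl ethers and esters are inert to this catalyst.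

Step 5
Reactants: 9 diethyl (4R)-4-[4-(benzyloxy)-3-methoxybenzyl]dihydrofuran-3,3(2H)-dicarboxylate
Product: 11 ethyl (3R,4R)-4-[4-(benzyloxy)-3-methoxybenzyl]tetrahydrofuran-3-carboxylate, via C3-epimeric ester mixture 10 (not isolated)
Conditions: LiCl (3 equiv), H2O (2 equiv), DMSO, 160 °C; crude, then NaOEt (0.2 equiv), EtOH, 50 °C
Reagents that add atoms: none
Why: Krapcho de-ethoxycarbonylation (chloride dealkylation, loss of CO2, protonation of the ester enolate) gives mixture 10, in which kinetic protonation anti to the benzyl group may favour cis; ethoxide equilibration through the ester enolate then moves C8 to the more stable trans arrangement while the non-acidic C8' is untouched, so C8 (R) is set by C8'. Ring opening by β-elimination of the C9 oxygen would be the reverse of a 5-endo-trig closure and is stereoelectronically disfavoured; residual cis ester is separable and can be resubjected.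

Step 6
Reactants: 11 ethyl (3R,4R)-4-[4-(benzyloxy)-3-methoxybenzyl]tetrahydrofuran-3-carboxylate
Product: 12 (3R,4R)-4-[4-(benzyloxy)-3-methoxybenzyl]-N-methoxy-N-methyltetrahydrofuran-3-carboxamide
Conditions: MeNH(OMe)·HCl (1.5 equiv), i-PrMgCl (3.0 equiv), THF, −20 to 0 °C
Reagents that add atoms: N,O-dimethylhydroxylamine hydrochloride, CNOC.Cl
Why: Direct aminolysis of the ester by the chloromagnesium amide formed in the flask (Weinreb amide synthesis); any C8 epimerisation by the basic amide can only lead toward the favoured trans isomer.

Step 7
Reactants: 13 4-bromo-2,6-dimethoxyphenol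
Product: 14 2-(benzyloxy)-5-bromo-1,3-dimethoxybenzene
Conditions: BnBr, K2CO3, DMF, 50 °C
Reagents that add atoms: benzyl bromide, BrCc1ccccc1
Why: Williamson ether synthesis; gentle warming compensates for the two flanking methoxy groups.

Step 8
Reactants: 14 2-(benzyloxy)-5-bromo-1,3-dimethoxybenzene; 12 (3R,4R)-4-[4-(benzyloxy)-3-methoxybenzyl]-N-methoxy-N-methyltetrahydrofuran-3-carboxamide
Product: 16 [4-(benzyloxy)-3,5-dimethoxyphenyl]{(3R,4R)-4-[4-(benzyloxy)-3-methoxybenzyl]tetrahydrofuran-3-yl}methanone, via aryllithium 15 (not isolated)
Conditions: 14 (1.3 equiv), n-BuLi (1.25 equiv), THF, −78 °C; then 12, −78 to 0 °C; aq. NH4Cl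
Reagents that add atoms: none
Why: Bromine–lithium exchange gives 15, which adds once to the amide because the chelated tetrahedral adduct survives until the aqueous quench (Weinreb ketone synthesis); the ketone appears only on work-up, and the trans ketone is in any case the stable C8 epimer.

Step 9
Reactants: 16 [4-(benzyloxy)-3,5-dimethoxyphenyl]{(3R,4R)-4-[4-(benzyloxy)-3-methoxybenzyl]tetrahydrofuran-3-yl}methanone
Product: 17 (S)-[4-(benzyloxy)-3,5-dimethoxyphenyl]{(3R,4R)-4-[4-(benzyloxy)-3-methoxybenzyl]tetrahydrofuran-3-yl}methanol
Conditions: (R)-1-methyl-3,3-diphenyltetrahydro-1H,3H-pyrrolo[1,2-c][1,3,2]oxazaborole (20 mol %), BH3·SMe2 (1.0 equiv), THF, −20 °C; MeOH, then aqueous work-up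
Reagents that add atoms: none
Why: Corey–Bakshi–Shibata reduction: the oxazaborolidine–borane complex binds the carbonyl lone pair anti to the aryl group (aryl as the large substituent) and delivers hydride within the complex to one face, which with the (R)-catalyst gives (S) at C7 (O > aryl > C8 > H); reagent control is expected to override the modest bias of C8.

Step 10
Reactants: 17 (S)-[4-(benzyloxy)-3,5-dimethoxyphenyl]{(3R,4R)-4-[4-(benzyloxy)-3-methoxybenzyl]tetrahydrofuran-3-yl}methanol
Product: 18 4-{(S)-hydroxy[(3R,4R)-4-(4-hydroxy-3-methoxybenzyl)tetrahydrofuran-3-yl]methyl}-2,6-dimethoxyphenol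
Conditions: H2 (1 atm), Pd/C (10 %), EtOAc, 25 °C
Reagents that add atoms: none
Why: Hydrogenolysis of two aryl benzyl ethers in a neutral solvent; phenolic benzyl ethers cleave much faster than the C7–O bond of a benzylic alcohol under these conditions, as in the routine debenzylation of arylglycerol lignin models, and the reaction is stopped once debenzylation is complete.

## Compound list

1 | diethyl malonate | CCOC(=O)CC(=O)OCC | starting material
2 | diethyl methylidenemalonate | C=C(C(=O)OCC)C(=O)OCC | intermediate
3 | 4-iodo-2-methoxyphenol | COc1cc(I)ccc1O | starting material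
4 | 1-(benzyloxy)-4-iodo-2-methoxybenzene | COc1cc(I)ccc1OCc1ccccc1 | intermediate
5 | propargyl alcohol (prop-2-yn-1-ol) | C#CCO | starting material
6 | potassium prop-2-yn-1-olate | [K+].[O-]CC#C | intermediate (not isolated)
7 | potassium enolate of diethyl 2-[(prop-2-yn-1-yloxy)methyl]malonate | [K+].CCOC(=O)[C-](COCC#C)C(=O)OCC | intermediate (not isolated)
8 | diethyl (Z)-4-[4-(benzyloxy)-3-methoxybenzylidene]dihydrofuran-3,3(2H)-dicarboxylate | CCOC(=O)C1(C(=O)OCC)COC/C1=C\c1ccc(OCc2ccccc2)c(OC)c1 | intermediate
9 | diethyl (4R)-4-[4-(benzyloxy)-3-methoxybenzyl]dihydrofuran-3,3(2H)-dicarboxylate | COc1cc(C[C@H]2COCC2(C(=O)OCC)C(=O)OCC)ccc1OCc1ccccc1 | intermediate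
10 | ethyl (4R)-4-[4-(benzyloxy)-3-methoxybenzyl]tetrahydrofuran-3-carboxylate, mixture of C3 epimers | COc1cc(C[C@H]2COCC2C(=O)OCC)ccc1OCc1ccccc1 | intermediate (not isolated)
11 | ethyl (3R,4R)-4-[4-(benzyloxy)-3-methoxybenzyl]tetrahydrofuran-3-carboxylate (trans) | COc1cc(C[C@H]2COC[C@@H]2C(=O)OCC)ccc1OCc1ccccc1 | intermediate
12 | (3R,4R)-4-[4-(benzyloxy)-3-methoxybenzyl]-N-methoxy-N-methyltetrahydrofuran-3-carboxamide | COc1cc(C[C@H]2COC[C@@H]2C(=O)N(C)OC)ccc1OCc1ccccc1 | intermediate
13 | 4-bromo-2,6-dimethoxyphenol | COc1cc(Br)cc(OC)c1O | starting material
14 | 2-(benzyloxy)-5-bromo-1,3-dimethoxybenzene | COc1cc(Br)cc(OC)c1OCc1ccccc1 | intermediate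
15 | [4-(benzyloxy)-3,5-dimethoxyphenyl]lithium | [Li]c1cc(OC)c(OCc2ccccc2)c(OC)c1 | intermediate (not isolated)
16 | [4-(benzyloxy)-3,5-dimethoxyphenyl]{(3R,4R)-4-[4-(benzyloxy)-3-methoxybenzyl]tetrahydrofuran-3-yl}methanone | COc1cc(C[C@H]2COC[C@@H]2C(=O)c2cc(OC)c(OCc3ccccc3)c(OC)c2)ccc1OCc1ccccc1 | intermediate
17 | (S)-[4-(benzyloxy)-3,5-dimethoxyphenyl]{(3R,4R)-4-[4-(benzyloxy)-3-methoxybenzyl]tetrahydrofuran-3-yl}methanol | COc1cc(C[C@H]2COC[C@@H]2[C@H](O)c2cc(OC)c(OCc3ccccc3)c(OC)c2)ccc1OCc1ccccc1 | intermediate
18 | 4-{(S)-hydroxy[(3R,4R)-4-(4-hydroxy-3-methoxybenzyl)tetrahydrofuran-3-yl]methyl}-2,6-dimethoxyphenol, (7S,8R,8'R) | COc1cc(C[C@H]2COC[C@@H]2[C@H](O)c2cc(OC)c(O)c(OC)c2)ccc1O | target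

## Step count and risks

Total: 10 steps. Longest linear sequence: 8 steps (1, 3, 4, 5, 6, 8, 9, 10; from 1 to 18).

Step 3 (key step). What may go wrong: anionic oligomerisation of 2 (carbon Michael addition of enolate 7 to further 2 competing with oxygen addition of 6), reversal of the oxygen addition, and at the palladium stage direct coupling of the terminal alkyne or protonation of the vinylpalladium intermediate instead of reductive elimination. Fallback, from 5 and 1, returning at 7 and 8: the O–C9 bond is made beforehand without 2. Propargyl alcohol 5 is converted (paraformaldehyde, HCl gas, 0 °C) into chloromethyl prop-2-yn-1-yl ether F1. F1 alkylates the sodium enolate of 1 (NaH, THF, 0 °C) to give diethyl 2-[(prop-2-yn-1-yloxy)methyl]malonate F2. Deprotonation of F2 with KOtBu gives the same enolate 7, and cyclisation–arylation with 4 under the palladium conditions of step 3 leads to 8.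

Step 4. What may go wrong: slow or incomplete hydrogenation because the quaternary C8 shields the alkene, or insufficient facial selectivity for an alkene whose two carbon substituents differ in size but not in kind. Fallback, from 8, returning at 12:
- Hydrogenation with the achiral complex [Ir(cod)(PCy3)(py)]PF6 (H2, CH2Cl2) gives racemic diethyl 4-[4-(benzyloxy)-3-methoxybenzyl]dihydrofuran-3,3(2H)-dicarboxylate F3.
- Krapcho de-ethoxycarbonylation (LiCl, H2O, DMSO, 160 °C) gives ethyl 4-[4-(benzyloxy)-3-methoxybenzyl]tetrahydrofuran-3-carboxylate as a stereoisomer mixture F4.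
- NaOEt in EtOH followed by aqueous NaOH equilibrates and saponifies it to racemic trans-4-[4-(benzyloxy)-3-methoxybenzyl]tetrahydrofuran-3-carboxylic acid F5.
- Classical resolution by crystallisation gives 1-phenylethylammonium (3R,4R)-4-[4-(benzyloxy)-3-methoxybenzyl]tetrahydrofuran-3-carboxylate F6. The amine is taken as the enantiomer whose salt with the (3R,4R) acid is the less soluble one.
- Acidification with dilute HCl liberates (3R,4R)-4-[4-(benzyloxy)-3-methoxybenzyl]tetrahydrofuran-3-carboxylic acid F7, which is coupled with N,O-dimethylhydroxylamine hydrochloride (EDC, HOBt, i-Pr2NEt, CH2Cl2) to 12.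

Step 9. What may go wrong: poor facial selectivity, because the α-branched ring substituent is closer in size to the aryl group than a methyl would be and the bias of C8 may oppose the catalyst. Fallback, from 16, returning at 17: reduction with NaBH4 (MeOH, 0 °C) gives both C7 epimers and 17 is separated by chromatography. The other epimer, (R)-[4-(benzyloxy)-3,5-dimethoxyphenyl]{(3R,4R)-4-[4-(benzyloxy)-3-methoxybenzyl]tetrahydrofuran-3-yl}methanol F8, is inverted by a Mitsunobu reaction (4-nitrobenzoic acid, PPh3, diisopropyl azodicarboxylate, THF) to (S)-[4-(benzyloxy)-3,5-dimethoxyphenyl]{(3R,4R)-4-[4-(benzyloxy)-3-methoxybenzyl]tetrahydrofuran-3-yl}methyl 4-nitrobenzoate F9. Methanolysis of F9 (K2CO3, MeOH) gives 17. The 4-alkoxy group of ring B is twisted out of conjugation by its two methoxy neighbours, which should limit ionisation during the inversion.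

Step 10. What may go wrong: over-reduction, that is hydrogenolysis of the benzylic C7–O bond once the para-phenol of ring B is free. Fallback, from 16, returning at 18: the benzyl groups are exchanged before C7 becomes a carbinol.
- Hydrogenolysis of 16 (H2, Pd/C, EtOAc) gives (4-hydroxy-3,5-dimethoxyphenyl)[(3R,4R)-4-(4-hydroxy-3-methoxybenzyl)tetrahydrofuran-3-yl]methanone F10.
- Silylation (TBSCl, imidazole, DMF) gives the bis(tert-butyldimethylsilyl) ether F11.
- CBS reduction under the conditions of step 9 gives the bis(silyl) (S)-alcohol F12.
- Bu4NF buffered with AcOH (THF, 0 °C) removes both silyl groups under non-reductive, near-neutral conditions to give 18.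

## Further compounds

F1 | step 3 | chloromethyl prop-2-yn-1-yl ether | C#CCOCCl
F2 | step 3 | diethyl 2-[(prop-2-yn-1-yloxy)methyl]malonate | CCOC(=O)C(COCC#C)C(=O)OCC
F3 | step 4 | racemic diethyl 4-[4-(benzyloxy)-3-methoxybenzyl]dihydrofuran-3,3(2H)-dicarboxylate | CCOC(=O)C1(C(=O)OCC)COCC1Cc1ccc(OCc2ccccc2)c(OC)c1
F4 | step 4 | ethyl 4-[4-(benzyloxy)-3-methoxybenzyl]tetrahydrofuran-3-carboxylate, stereoisomer mixture | CCOC(=O)C1COCC1Cc1ccc(OCc2ccccc2)c(OC)c1
F5 | step 4 | racemic trans-4-[4-(benzyloxy)-3-methoxybenzyl]tetrahydrofuran-3-carboxylic acid (both enantiomers written) | COc1cc(C[C@H]2COC[C@@H]2C(=O)O)ccc1OCc1ccccc1.COc1cc(C[C@@H]2COC[C@H]2C(=O)O)ccc1OCc1ccccc1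
F6 | step 4 | 1-phenylethylammonium (3R,4R)-4-[4-(benzyloxy)-3-methoxybenzyl]tetrahydrofuran-3-carboxylate (amine stereochemistry not shown) | COc1cc(C[C@H]2COC[C@@H]2C([O-])=O)ccc1OCc1ccccc1.CC([NH3+])c1ccccc1
F7 | step 4 | (3R,4R)-4-[4-(benzyloxy)-3-methoxybenzyl]tetrahydrofuran-3-carboxylic acid | COc1cc(C[C@H]2COC[C@@H]2C(=O)O)ccc1OCc1ccccc1
F8 | step 9 | (R)-[4-(benzyloxy)-3,5-dimethoxyphenyl]{(3R,4R)-4-[4-(benzyloxy)-3-methoxybenzyl]tetrahydrofuran-3-yl}methanol | COc1cc(C[C@H]2COC[C@@H]2[C@@H](O)c2cc(OC)c(OCc3ccccc3)c(OC)c2)ccc1OCc1ccccc1
F9 | step 9 | (S)-[4-(benzyloxy)-3,5-dimethoxyphenyl]{(3R,4R)-4-[4-(benzyloxy)-3-methoxybenzyl]tetrahydrofuran-3-yl}methyl 4-nitrobenzoate | COc1cc(C[C@H]2COC[C@@H]2[C@H](OC(=O)c2ccc(cc2)[N+](=O)[O-])c2cc(OC)c(OCc3ccccc3)c(OC)c2)ccc1OCc1ccccc1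
F10 | step 10 | (4-hydroxy-3,5-dimethoxyphenyl)[(3R,4R)-4-(4-hydroxy-3-methoxybenzyl)tetrahydrofuran-3-yl]methanone | COc1cc(C[C@H]2COC[C@@H]2C(=O)c2cc(OC)c(O)c(OC)c2)ccc1O
F11 | step 10 | {4-[(tert-butyldimethylsilyl)oxy]-3,5-dimethoxyphenyl}[(3R,4R)-4-{4-[(tert-butyldimethylsilyl)oxy]-3-methoxybenzyl}tetrahydrofuran-3-yl]methanone | COc1cc(C[C@H]2COC[C@@H]2C(=O)c2cc(OC)c(O[Si](C)(C)C(C)(C)C)c(OC)c2)ccc1O[Si](C)(C)C(C)(C)C
F12 | step 10 | (S)-{4-[(tert-butyldimethylsilyl)oxy]-3,5-dimethoxyphenyl}[(3R,4R)-4-{4-[(tert-butyldimethylsilyl)oxy]-3-methoxybenzyl}tetrahydrofuran-3-yl]methanol | COc1cc(C[C@H]2COC[C@@H]2[C@H](O)c2cc(OC)c(O[Si](C)(C)C(C)(C)C)c(OC)c2)ccc1O[Si](C)(C)C(C)(C)C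
A1 | alternative 1 | (5R)-5-{[(1R,2S,5R)-5-methyl-2-(propan-2-yl)cyclohexyl]oxy}furan-2(5H)-one | O=C1O[C@@H](O[C@@H]2C[C@H](C)CC[C@H]2C(C)C)C=C1
A2 | alternative 1 | 2-[4-(benzyloxy)-3,5-dimethoxyphenyl]-1,3-dithiane | COc1cc(C2SCCCS2)cc(OC)c1OCc1ccccc1
A3 | alternative 1 | 1-(benzyloxy)-4-(bromomethyl)-2-methoxybenzene | COc1cc(CBr)ccc1OCc1ccccc1
A4 | alternative 1 | trans,trans-3-[4-(benzyloxy)-3-methoxybenzyl]-4-{2-[4-(benzyloxy)-3,5-dimethoxyphenyl]-1,3-dithian-2-yl}-5-(l-menthyloxy)dihydrofuran-2(3H)-one | COc1cc(C[C@H]2C(=O)O[C@@H](O[C@@H]3C[C@H](C)CC[C@H]3C(C)C)[C@@H]2C4(c5cc(OC)c(OCc6ccccc6)c(OC)c5)SCCCS4)ccc1OCc1ccccc1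
A5 | alternative 2 | (E)-configured (phenylselanyl)methyl ether of the C7-silylated, bis-benzylated seco precursor (C7 S, C8 as in the target) | COc1cc(/C=C/[C@H](COC[Se]c2ccccc2)[C@H](O[Si](C)(C)C(C)(C)C)c2cc(OC)c(OCc3ccccc3)c(OC)c2)ccc1OCc1ccccc1
A6 | alternative 2 | tert-butyldimethylsilyl ether of the target with both phenols benzylated | COc1cc(C[C@H]2COC[C@@H]2[C@H](O[Si](C)(C)C(C)(C)C)c2cc(OC)c(OCc3ccccc3)c(OC)c2)ccc1OCc1ccccc1
A7 | alternative 3 | 4-benzyl-3-{(E)-4-[4-(benzyloxy)-3-methoxyphenyl]but-2-enoyl}oxazolidin-2-one (auxiliary stereochemistry not shown here or in A10) | O=C1OCC(Cc2ccccc2)N1C(=O)/C=C/Cc1ccc(OCc2ccccc2)c(OC)c1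
A8 | alternative 3 | chloromethyl (trimethylsilyl)methyl ether | C[Si](C)(C)COCCl
A9 | alternative 3 | unsubstituted carbonyl ylide (methylideneoxoniomethanide) | C=[O+][CH2-]
A10 | alternative 3 | 4-benzyl-3-{[(3R,4R)-4-(4-benzyloxy-3-methoxybenzyl)tetrahydrofuran-3-yl]carbonyl}oxazolidin-2-one | O=C1OCC(Cc2ccccc2)N1C(=O)[C@H]1COC[C@@H]1Cc1ccc(OCc2ccccc2)c(OC)c1
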